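**Strategy**

The route rests on cutting C10–C11 (numbering from the carbinol carbon), a CH2–CH2 bond inside the unfunctionalised polymethylene run C2–C13 that separates the hydroxyl terminus from the C14–C17 diyne and the furan ring. Because neither carbon carries a handle, both are generated as primary alkyl radicals from carboxylic acids one carbon longer: a nickel-electrocatalytic doubly decarboxylative coupling unites, in one operation, the in-situ N-hydroxyphthalimide esters of 12-(furan-2-yl)dodeca-5,7-diynoic acid and monomethyl undecanedioate, each losing CO2. The diyne is assembled beforehand by Cadiot–Chodkiewicz coupling; the C1 ester is reduced last.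

Key step: step 5

Remark on the chemistry: the target has no stereocentre and no stereogenic double bond, so it is achiral and no stereocontrol is needed. Monomethyl undecanedioate (9) is assumed to be commercially available.

**Route**

Step 1
Reactants: 1 furan; 2 1-bromo-4-chlorobutane
Product: 4 2-(4-chlorobutyl)furan, via 2-furyllithium 3 (not isolated)
Conditions: n-BuLi, THF, −78 → 0 °C; then 2, −78 °C → rt
Reagents that add atoms: n-butyllithium, [Li]CCCC (supplies only the lithium of intermediate 3; no atom reaches 4)
Why: Furan is lithiated at C2, the C–H bond acidified by the ring oxygen, and the 2-furyllithium displaces bromide, the better leaving group of 2, in an SN2 alkylation (heteroaryllithium alkylation), leaving the chloride for step 2.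

Step 2
Reactants: 4 2-(4-chlorobutyl)furan
Product: 5 2-(hex-5-yn-1-yl)furan
Conditions: lithium acetylide–ethylenediamine, NaI (cat.), DMSO, 10 °C → rt
Reagents that add atoms: lithium acetylide–ethylenediamine complex, [Li]C#C.NCCN
Why: SN2 alkynylation of the primary chloride by lithium acetylide in DMSO, helped by iodide catalysis (in-situ Finkelstein exchange), should install the terminal alkyne while the furan ring stays inert to the base.

Step 3
Reactants: 6 hex-5-ynoic acid
Product: 7 6-bromohex-5-ynoic acid
Conditions: NBS, AgNO3 (cat.), acetone, rt, dark
Reagents that add atoms: N-bromosuccinimide, O=C1CCC(=O)N1Br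
Why: Silver-catalysed electrophilic bromination of a terminal alkyne with NBS is selective for the sp C–H bond and should tolerate the free carboxylic acid.

Step 4
Reactants: 5 2-(hex-5-yn-1-yl)furan; 7 6-bromohex-5-ynoic acid
Product: 8 12-(furan-2-yl)dodeca-5,7-diynoic acid
Conditions: CuCl (cat.), NH2OH·HCl, 30% aq. n-BuNH2, MeOH/THF, 0 °C → rt; then aq. citric acid to pH 4
Reagents that add atoms: none
Why: Cadiot–Chodkiewicz coupling, in which the copper(I) acetylide of 5 should couple with bromoalkyne 7 (dissolved as its ammonium carboxylate) to give the unsymmetrical 1,3-diyne, with hydroxylamine keeping copper in the +1 state to suppress oxidative homocoupling.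

Step 5
Reactants: 8 12-(furan-2-yl)dodeca-5,7-diynoic acid; 9 11-methoxy-11-oxoundecanoic acid (monomethyl undecanedioate, threefold excess)
Product: 12 methyl 21-(furan-2-yl)henicosa-14,16-diynoate, via furyl-diynoic NHPI ester 10 (not isolated), via methyl-ester NHPI ester 11 (not isolated)
Conditions: NHPI, DIC, DMAP (cat.), CH2Cl2, rt; concentrate; then NiCl2·6H2O (20 mol%), 2,2′:6′,2″-terpyridine (20 mol%), AgNO3 (0.3 equiv), NaI, DMF, Mg(+)/RVC(−), constant current (ca. 2.5 F/mol), rt; aq. NH4Cl work-up
Reagents that add atoms: N-hydroxyphthalimide, O=C1c2ccccc2C(=O)N1O (its atoms stay only in intermediates 10 and 11 and leave as phthalimide; none reaches 12)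
Why: This is a Ni-electrocatalytic doubly decarboxylative Csp3–Csp3 cross-coupling of two redox-active esters, the reductive like-polarity counterpart of a mixed Kolbe coupling: cathodically generated low-valent (terpyridine)nickel transfers one electron to each N-acyloxyphthalimide, which fragments with loss of phthalimide anion and CO2 to the primary radicals MeO2C(CH2)9• and •(CH2)3C≡C–C≡C(CH2)4-furyl. Sequential capture at nickel should give a dialkylnickel species whose reductive elimination forges C10–C11, the magnesium anode supplying the two electrons. No ring is closed and no stereocentre is formed. The selectivity needed is hetero- over homocoupling of two primary radicals, which is secured statistically by the threefold excess of the cheap half-ester partner 11, whose homodimer is removable by chromatography. Chemoselectivity should follow from the mild potential at which N-acyloxyphthalimides are reduced, well short of what the internal 1,3-diyne, the furan ring or the methyl ester require, and from the absence of any terminal alkyne C–H that silver or nickel could metalate. The three-carbon spacer C11–C13 keeps the radical from 10 non-propargylic (no allenyl coupling) and allows only slow 4-exo or 5-endo-dig cyclisation, so capture by nickel should win.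

Step 6
Reactants: 12 methyl 21-(furan-2-yl)henicosa-14,16-diynoate
Product: 13 21-(furan-2-yl)henicosa-14,16-diyn-1-ol
Conditions: LiAlH4, THF, 0 °C; Fieser work-up (H2O, aq. NaOH)
Reagents that add atoms: none
Why: Hydride reduction of the methyl ester to the primary alcohol (LiAlH4 ester reduction) should be fast at 0 °C, whereas the unactivated internal diyne, which has no directing propargylic hydroxyl, and the furan should not be touched.

**Compound list**

1 | furan | c1ccoc1 | starting material
2 | 1-bromo-4-chlorobutane | ClCCCCBr | starting material
3 | 2-furyllithium | [Li]c1ccco1 | intermediate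
4 | 2-(4-chlorobutyl)furan | ClCCCCc1ccco1 | intermediate
5 | 2-(hex-5-yn-1-yl)furan | C#CCCCCc1ccco1 | intermediate
6 | hex-5-ynoic acid | C#CCCCC(=O)O | starting material
7 | 6-bromohex-5-ynoic acid | BrC#CCCCC(=O)O | intermediate
8 | 12-(furan-2-yl)dodeca-5,7-diynoic acid | OC(=O)CCCC#CC#CCCCCc1ccco1 | intermediate
9 | 11-methoxy-11-oxoundecanoic acid (monomethyl undecanedioate) | COC(=O)CCCCCCCCCC(=O)O | starting material
10 | 1,3-dioxoisoindolin-2-yl 12-(furan-2-yl)dodeca-5,7-diynoate | O=C(CCCC#CC#CCCCCc1ccco1)ON1C(=O)c2ccccc2C1=O | intermediate
11 | 1-(1,3-dioxoisoindolin-2-yl) 11-methyl undecanedioate | COC(=O)CCCCCCCCCC(=O)ON1C(=O)c2ccccc2C1=O | intermediate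
12 | methyl 21-(furan-2-yl)henicosa-14,16-diynoate | COC(=O)CCCCCCCCCCCCC#CC#CCCCCc1ccco1 | intermediate
13 | 21-(furan-2-yl)henicosa-14,16-diyn-1-ol | OCCCCCCCCCCCCCC#CC#CCCCCc1ccco1 | target

**Step count**

Total steps: 6. Longest linear sequence: 5 (steps 1, 2, 4, 5, 6).

**Steps most likely to fail, with fallbacks**

Step 5. The coupling may be eroded by homocoupling outcompeting heterocoupling of the two primary radicals, by low-valent nickel engaging the conjugated diyne (oligomerisation), or by hydrolysis of the in-situ active esters before electrolysis. The fallback forms the same C10–C11 bond by a one-pot hydroboration/B-alkyl Suzuki–Miyaura sp3–sp3 coupling. It sets out from 5: commercial 5-bromopent-1-yne (BrCCCC#C) is brominated at the alkyne terminus (NBS, cat. AgNO3, acetone) to 1,5-dibromopent-1-yne F1. F1 is joined to 5 under Cadiot–Chodkiewicz conditions (CuCl, NH2OH·HCl, aq. n-BuNH2, 0 °C, short contact time) to give 2-(11-bromoundeca-5,7-diyn-1-yl)furan F2. Commercial methyl dec-9-enoate (COC(=O)CCCCCCCCC=C) is hydroborated anti-Markovnikov with 9-BBN (THF, rt) to methyl 10-(9-borabicyclo[3.3.1]nonan-9-yl)decanoate F3. F3 is coupled in the same flask with F2 (Pd(OAc)2, PCy3, K3PO4·H2O, THF, rt) to give 12, where the route is rejoined before step 6.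

Step 4. The bromoalkyne may undergo reductive homocoupling or lose bromine before it meets the copper acetylide, giving symmetric diynes instead of the cross product. The fallback replaces the alkyne/haloalkyne union by an oxidative Glaser–Hay heterocoupling of two terminal alkynes. It sets out from 5 and 6, the inexpensive acid 6 being used in about fivefold excess (CuCl, TMEDA, air, acetone, rt), bypasses 7 and returns at 8, which is separated from the symmetric diacid and the bis-furyl diyne by chromatography. No new compound is needed.

Step 2. The strongly basic DMSO medium may cause migration of the terminal triple bond, or displacement of the primary chloride may be sluggish and lose out to elimination. The fallback uses a silyl-capped acetylide and a separate unmasking. It sets out from 4: lithium (trimethylsilyl)acetylide F4, made from ethynyltrimethylsilane (C#C[Si](C)(C)C) and n-BuLi in THF, is alkylated with 4 (THF/DMPU, cat. NaI, 50 °C) to give 2-[6-(trimethylsilyl)hex-5-yn-1-yl]furan F5. Methanolysis of the C–Si bond (K2CO3, MeOH, rt) then returns to the route at 5.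

**Further compounds**

F1 | step 5 | 1,5-dibromopent-1-yne | BrC#CCCCBr
F2 | step 5 | 2-(11-bromoundeca-5,7-diyn-1-yl)furan | BrCCCC#CC#CCCCCc1ccco1
F3 | step 5 | methyl 10-(9-borabicyclo[3.3.1]nonan-9-yl)decanoate | COC(=O)CCCCCCCCCB1C2CCCC1CCC2
F0 | step 4 | none | none
F4 | step 2 | lithium (trimethylsilyl)acetylide | [Li]C#C[Si](C)(C)C
F5 | step 2 | 2-[6-(trimethylsilyl)hex-5-yn-1-yl]furan | C[Si](C)(C)C#CCCCCc1ccco1
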